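**Plan**

Numbering: lactone O1, C2 (C=O), C3, C4, C5; ring A is the 3,4-dimethoxyphenyl group on the C3 methylene, ring B the 3,4,5-trimethoxyphenyl group on the C4 methylene.
Retrosynthesis: cut O1–C2 (lactonisation), then C4–C5 (one-carbon insertion into a C4–B bond), then C3–C4 together with ring B–CH2 (one three-component coupling), and last ring A–CH2 (aryl Grignard allylation).
Enabling feature: C4 and its exocyclic CH2 are two adjacent carbons between C3 and ring B, so they map onto a vinyl group on boron that takes the C3 alkenyl carbon at its inner carbon and ring B at its outer carbon; boron stays on C4 as the handle for C5.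
Forward: ring A is joined to the propenyl unit (C3 and the future C2), the coupling completes the open chain, boron is exchanged for CH2OH (C5), the exocyclic =CH2 is oxidised to the C2 acid, and the lactone, the only ring formed, closes last.
Stereochemistry: C4 is set by the chiral bisphosphine–palladium catalyst in the coupling and carried on with retention; C3 is set at the end by base equilibration to the trans lactone under control of C4.

Key step: step 3

Assumption: the (Sp,Sp) antipode of the MandyPhos ligand is taken to favour the (R)-configured allylic boronate; the sense is to be confirmed on the derived primary alcohol, and if it is reversed the mirror-image ligand is used with no other change.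

**Route**

Step 1
Reactants: 1 4-bromo-1,2-dimethoxybenzene; 2 2,3-dibromopropene
Product: 4 4-(2-bromoprop-2-en-1-yl)-1,2-dimethoxybenzene, via aryl Grignard reagent 3 (not isolated)
Conditions: Mg, I2 (cat.), THF, reflux; then 2, CuI (5 mol%), THF, 0 °C to rt
Reagents that add atoms: none
Why: Copper-catalysed allylic substitution by an aryl Grignard reagent displaces the allylic bromide of 2 (SN2 and SN2' attack give the same product) and leaves the vinylic C–Br bond untouched.

Step 2
Reactants: 5 3,4,5-trimethoxyphenol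
Product: 6 3,4,5-trimethoxyphenyl trifluoromethanesulfonate
Conditions: Tf2O, pyridine, CH2Cl2, 0 °C
Reagents that add atoms: trifluoromethanesulfonic anhydride, O=S(=O)(OS(=O)(=O)C(F)(F)F)C(F)(F)F
Why: O-Sulfonylation of a phenol with triflic anhydride and pyridine is a standard triflation, and the phenolic oxygen is the only nucleophilic site.

Step 3
Reactants: 4 4-(2-bromoprop-2-en-1-yl)-1,2-dimethoxybenzene; 7 vinylboronic acid pinacol ester; 6 3,4,5-trimethoxyphenyl trifluoromethanesulfonate
Product: 10 2-[(R)-3-(3,4-dimethoxybenzyl)-1-(3,4,5-trimethoxyphenyl)but-3-en-2-yl]-4,4,5,5-tetramethyl-1,3,2-dioxaborolane, via alkenyllithium 8 (not isolated), via borate complex 9 (not isolated)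
Conditions: t-BuLi (2.0 equiv), Et2O, −78 °C; then 7, −78 °C to rt; solvent switch to THF; 6, Pd(OAc)2 (2 mol%), (Sp,Sp)-1,1'-bis[bis(3,5-dimethylphenyl)phosphino]-2,2'-bis[(R)-α-(dimethylamino)benzyl]ferrocene (MandyPhos ligand, 2.4 mol%), KOTf (1.5 equiv), THF, 60 °C
Reagents that add atoms: none
Why: Bromine–lithium exchange on 4 gives alkenyllithium 8, which adds to boron of 7 to form the bis(alkenyl)borate 9, while oxidative addition of triflate 6 to zerovalent palladium gives a cationic aryl complex of divalent palladium that binds the unsubstituted vinyl group of 9. The 2-substituted alkenyl group then shifts from boron to the boron-bearing vinyl carbon anti to the metal (1,2-metallate shift), making C3–C4, and reductive elimination from the resulting alkylpalladium joins ring B to the former vinyl terminus. The closest known reaction type is the enantioselective palladium-catalysed conjunctive cross-coupling of bis(alkenyl)borates with aryl triflates, which gives α-chiral allylic boronates. No ring closes. The C4 stereocentre is set in the metallate shift by the chiral bisphosphine on palladium, which selects one face of the bound vinyl group. The step needs activation of the plain vinyl group and not of the 1,1-disubstituted alkenyl group, and it needs the metallate shift to outrun direct Suzuki–Miyaura transmetallation and β-hydride elimination; the lower steric demand of the vinyl group, the wide-bite-angle ligand, the weakly coordinating triflate and KOTf as bromide scavenger are expected to secure this.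

Step 4
Reactants: 10 2-[(R)-3-(3,4-dimethoxybenzyl)-1-(3,4,5-trimethoxyphenyl)but-3-en-2-yl]-4,4,5,5-tetramethyl-1,3,2-dioxaborolane
Product: 12 (R)-3-(3,4-dimethoxybenzyl)-2-(3,4,5-trimethoxybenzyl)but-3-en-1-ol, via homologated boronate 11 (not isolated)
Conditions: BrCH2Cl (3 equiv), n-BuLi (2.5 equiv), THF, −78 °C to rt; then NaOH (3 M aq.), H2O2 (30%), 0 °C to rt
Reagents that add atoms: bromochloromethane, ClCBr; hydrogen peroxide, OO
Why: Matteson homologation, in which chloromethyllithium formed in situ adds to boron and C4 migrates with retention while chloride leaves, gives the primary boronate 11, and alkaline peroxide oxidation of its C–B bond gives the C5 alcohol without touching the C4 centre.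

Step 5
Reactants: 12 (R)-3-(3,4-dimethoxybenzyl)-2-(3,4,5-trimethoxybenzyl)but-3-en-1-ol
Product: 13 tert-butyl{[(R)-3-(3,4-dimethoxybenzyl)-2-(3,4,5-trimethoxybenzyl)but-3-en-1-yl]oxy}dimethylsilane
Conditions: TBSCl, imidazole, DMF, rt
Reagents that add atoms: tert-butyldimethylsilyl chloride, CC(C)(C)[Si](C)(C)Cl
Why: Imidazole-mediated silylation of a primary alcohol masks the C5 oxygen so that the two chain termini stay distinct during the later oxidation.

Step 6
Reactants: 13 tert-butyl{[(R)-3-(3,4-dimethoxybenzyl)-2-(3,4,5-trimethoxybenzyl)but-3-en-1-yl]oxy}dimethylsilane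
Product: 15 (2RS,3R)-4-[(tert-butyldimethylsilyl)oxy]-2-(3,4-dimethoxybenzyl)-3-(3,4,5-trimethoxybenzyl)butan-1-ol, via alkylborane 14 (not isolated)
Conditions: 9-BBN, THF, rt to 50 °C; then NaOH (3 M aq.), H2O2 (30%), 0 °C to rt
Reagents that add atoms: hydrogen peroxide, OO
Why: Anti-Markovnikov hydroboration of the 1,1-disubstituted alkene with 9-BBN puts boron on the terminal carbon (the future C2) and peroxide oxidation gives the primary alcohol; the new C3 centre forms without reliable control and is corrected in step 9.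

Step 7
Reactants: 15 (2RS,3R)-4-[(tert-butyldimethylsilyl)oxy]-2-(3,4-dimethoxybenzyl)-3-(3,4,5-trimethoxybenzyl)butan-1-ol
Product: 16 (2RS,3R)-4-[(tert-butyldimethylsilyl)oxy]-2-(3,4-dimethoxybenzyl)-3-(3,4,5-trimethoxybenzyl)butanoic acid
Conditions: TEMPO (20 mol%), PhI(OAc)2 (2.5 equiv), MeCN/H2O (1:1), rt
Reagents that add atoms: water, O
Why: Oxoammonium (TEMPO) oxidation with PhI(OAc)2 in aqueous acetonitrile takes a primary alcohol through the aldehyde hydrate to the carboxylic acid under near-neutral conditions that the silyl ether and the aryl methyl ethers should tolerate.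

Step 8
Reactants: 16 (2RS,3R)-4-[(tert-butyldimethylsilyl)oxy]-2-(3,4-dimethoxybenzyl)-3-(3,4,5-trimethoxybenzyl)butanoic acid
Product: 18 (3RS,4R)-3-(3,4-dimethoxybenzyl)-4-(3,4,5-trimethoxybenzyl)dihydrofuran-2(3H)-one, via hydroxy acid 17 (not isolated)
Conditions: HCl (2 M aq.), THF, rt
Reagents that add atoms: none
Why: Acid hydrolysis of the primary silyl ether frees the γ-hydroxy acid 17, which undergoes spontaneous acid-catalysed lactonisation (5-exo-trig acyl substitution) to the five-membered lactone with C4 unchanged.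

Step 9
Reactants: 18 (3RS,4R)-3-(3,4-dimethoxybenzyl)-4-(3,4,5-trimethoxybenzyl)dihydrofuran-2(3H)-one
Product: 19 (3R,4R)-3-(3,4-dimethoxybenzyl)-4-(3,4,5-trimethoxybenzyl)dihydrofuran-2(3H)-one
Conditions: DBU (1 equiv), toluene, 80 °C
Reagents that add atoms: none
Why: Base-mediated epimerisation through the lactone enolate acts only on C3, the sole acidic stereocentre, and should drain the cis isomer into the more stable trans lactone, so the fixed (4R) centre dictates (3R).

**Compound list**

1 | 4-bromo-1,2-dimethoxybenzene | COc1ccc(Br)cc1OC | starting material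
2 | 2,3-dibromopropene | C=C(Br)CBr | starting material
3 | 3,4-dimethoxyphenylmagnesium bromide | COc1ccc([Mg]Br)cc1OC | intermediate
4 | 4-(2-bromoprop-2-en-1-yl)-1,2-dimethoxybenzene | COc1ccc(CC(Br)=C)cc1OC | intermediate
5 | 3,4,5-trimethoxyphenol | COc1cc(O)cc(OC)c1OC | starting material
6 | 3,4,5-trimethoxyphenyl trifluoromethanesulfonate | COc1cc(OS(=O)(=O)C(F)(F)F)cc(OC)c1OC | intermediate
7 | vinylboronic acid pinacol ester | C=CB1OC(C)(C)C(C)(C)O1 | starting material
8 | [3-(3,4-dimethoxyphenyl)prop-1-en-2-yl]lithium | [Li]C(=C)Cc1ccc(OC)c(OC)c1 | intermediate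
9 | lithium [3-(3,4-dimethoxyphenyl)prop-1-en-2-yl](ethenyl)(2,3-dimethylbutane-2,3-diolato)borate | [Li+].C=C[B-]1(OC(C)(C)C(C)(C)O1)C(=C)Cc1ccc(OC)c(OC)c1 | intermediate
10 | 2-[(R)-3-(3,4-dimethoxybenzyl)-1-(3,4,5-trimethoxyphenyl)but-3-en-2-yl]-4,4,5,5-tetramethyl-1,3,2-dioxaborolane | CC1(C)OB(OC1(C)C)[C@@H](C(=C)Cc2ccc(OC)c(OC)c2)Cc3cc(OC)c(OC)c(OC)c3 | intermediate
11 | 2-[(R)-3-(3,4-dimethoxybenzyl)-2-(3,4,5-trimethoxybenzyl)but-3-en-1-yl]-4,4,5,5-tetramethyl-1,3,2-dioxaborolane | CC1(C)OB(OC1(C)C)C[C@@H](C(=C)Cc2ccc(OC)c(OC)c2)Cc3cc(OC)c(OC)c(OC)c3 | intermediate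
12 | (R)-3-(3,4-dimethoxybenzyl)-2-(3,4,5-trimethoxybenzyl)but-3-en-1-ol | OC[C@@H](C(=C)Cc1ccc(OC)c(OC)c1)Cc2cc(OC)c(OC)c(OC)c2 | intermediate
13 | tert-butyl{[(R)-3-(3,4-dimethoxybenzyl)-2-(3,4,5-trimethoxybenzyl)but-3-en-1-yl]oxy}dimethylsilane | CC(C)(C)[Si](C)(C)OC[C@@H](C(=C)Cc1ccc(OC)c(OC)c1)Cc2cc(OC)c(OC)c(OC)c2 | intermediate
14 | 9-[(2RS,3R)-4-[(tert-butyldimethylsilyl)oxy]-2-(3,4-dimethoxybenzyl)-3-(3,4,5-trimethoxybenzyl)butyl]-9-borabicyclo[3.3.1]nonane | CC(C)(C)[Si](C)(C)OC[C@@H](C(CB1C2CCCC1CCC2)Cc3ccc(OC)c(OC)c3)Cc4cc(OC)c(OC)c(OC)c4 | intermediate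
15 | (2RS,3R)-4-[(tert-butyldimethylsilyl)oxy]-2-(3,4-dimethoxybenzyl)-3-(3,4,5-trimethoxybenzyl)butan-1-ol | CC(C)(C)[Si](C)(C)OC[C@@H](C(CO)Cc1ccc(OC)c(OC)c1)Cc2cc(OC)c(OC)c(OC)c2 | intermediate
16 | (2RS,3R)-4-[(tert-butyldimethylsilyl)oxy]-2-(3,4-dimethoxybenzyl)-3-(3,4,5-trimethoxybenzyl)butanoic acid | CC(C)(C)[Si](C)(C)OC[C@@H](C(C(=O)O)Cc1ccc(OC)c(OC)c1)Cc2cc(OC)c(OC)c(OC)c2 | intermediate
17 | (2RS,3R)-2-(3,4-dimethoxybenzyl)-4-hydroxy-3-(3,4,5-trimethoxybenzyl)butanoic acid | OC[C@@H](C(C(=O)O)Cc1ccc(OC)c(OC)c1)Cc2cc(OC)c(OC)c(OC)c2 | intermediate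
18 | (3RS,4R)-3-(3,4-dimethoxybenzyl)-4-(3,4,5-trimethoxybenzyl)dihydrofuran-2(3H)-one (C3 epimers) | COc1ccc(CC2C(=O)OC[C@@H]2Cc2cc(OC)c(OC)c(OC)c2)cc1OC | intermediate
19 | (3R,4R)-3-(3,4-dimethoxybenzyl)-4-(3,4,5-trimethoxybenzyl)dihydrofuran-2(3H)-one | COc1ccc(C[C@H]2C(=O)OC[C@@H]2Cc2cc(OC)c(OC)c(OC)c2)cc1OC | target

**Step count and risks**

Total step count: 9. Longest linear sequence: 8 steps (steps 1 and 3 to 9, from 4-bromo-1,2-dimethoxybenzene); step 2 is a one-step side branch.

The three steps most likely to fail are steps 3, 4 and 7.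

Step 3. During the exchange, tert-butyllithium or the alkenyllithium may remove a benzylic–allylic proton or eliminate HBr towards an aryl allene. Bromide left from the exchange may also block alkene binding at the cationic palladium centre, so that the coupling stalls or drifts to direct Suzuki–Miyaura arylation. The fallback sets out from 4 and builds the same borate with the roles of the two boron partners exchanged. Miyaura borylation of 4 (B2pin2, PdCl2(PPh3)2, PPh3, KOPh, toluene, 50 °C) should give the alkenylboronate 2-[3-(3,4-dimethoxyphenyl)prop-1-en-2-yl]-4,4,5,5-tetramethyl-1,3,2-dioxaborolane F1, which is purified free of halide. Halide-free vinyllithium, made from tetravinylstannane and n-BuLi, is then added at 0 °C to give borate 9, where the route is rejoined and the coupling with 6 is run as in step 3.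

Step 4. The short-lived carbenoid may be captured incompletely by the hindered secondary allylic boronate, or it may insert a second time into the less hindered primary boronate once this has formed. The fallback sets out from 10 and replaces the direct methylene insertion by a two-stage insertion and reduction. Pre-formed dichloromethyllithium (CH2Cl2, n-BuLi, THF, −100 °C) adds once to boron, and ZnCl2-promoted migration with retention at C4 should give the α-chloroboronate 2-[(2R)-1-chloro-3-(3,4-dimethoxybenzyl)-2-(3,4,5-trimethoxybenzyl)but-3-en-1-yl]-4,4,5,5-tetramethyl-1,3,2-dioxaborolane F2 as a mixture at the chlorine-bearing carbon. Reduction with LiBHEt3, by hydride addition to boron and 1,2-shift with loss of chloride, gives boronate 11, which is oxidised as in step 4 to 12.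

Step 7. Partial loss of the silyl group in the mildly acidic aqueous medium would expose the C5 alcohol to the oxidant and erase the distinction between the two termini; the oxidation may also stop at the aldehyde. The fallback sets out from 15 and oxidises only after the C5 oxygen is tied up in a ring. Dess–Martin periodinane (CH2Cl2, NaHCO3, rt) should give the aldehyde (2RS,3R)-4-[(tert-butyldimethylsilyl)oxy]-2-(3,4-dimethoxybenzyl)-3-(3,4,5-trimethoxybenzyl)butanal F3. Aqueous HCl in THF removes the silyl group, and the hydroxy aldehyde closes to the lactol (2RS,3RS,4R)-3-(3,4-dimethoxybenzyl)-4-(3,4,5-trimethoxybenzyl)tetrahydrofuran-2-ol F4. Oxidation of the lactol with TEMPO (cat.) and PhI(OAc)2 in dry CH2Cl2 gives lactone 18, and the route is rejoined before step 9.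

**Further compounds**

F1 | step 3 | 2-[3-(3,4-dimethoxyphenyl)prop-1-en-2-yl]-4,4,5,5-tetramethyl-1,3,2-dioxaborolane | COc1ccc(CC(=C)B2OC(C)(C)C(C)(C)O2)cc1OC
F2 | step 4 | 2-[(2R)-1-chloro-3-(3,4-dimethoxybenzyl)-2-(3,4,5-trimethoxybenzyl)but-3-en-1-yl]-4,4,5,5-tetramethyl-1,3,2-dioxaborolane (epimers at C1) | CC1(C)OB(OC1(C)C)C(Cl)[C@@H](C(=C)Cc2ccc(OC)c(OC)c2)Cc3cc(OC)c(OC)c(OC)c3
F3 | step 7 | (2RS,3R)-4-[(tert-butyldimethylsilyl)oxy]-2-(3,4-dimethoxybenzyl)-3-(3,4,5-trimethoxybenzyl)butanal | CC(C)(C)[Si](C)(C)OC[C@@H](C(C=O)Cc1ccc(OC)c(OC)c1)Cc2cc(OC)c(OC)c(OC)c2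
F4 | step 7 | (2RS,3RS,4R)-3-(3,4-dimethoxybenzyl)-4-(3,4,5-trimethoxybenzyl)tetrahydrofuran-2-ol | COc1ccc(CC2C(O)OC[C@@H]2Cc2cc(OC)c(OC)c(OC)c2)cc1OC
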